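The leftover came first. If the two end groups are spent one for one, Wednesday's flask holds 0.00500 M of second end groups over the first, and any remedy has to work with that excess.

common to all: first end groups 0.10 M
- Wednesday's: second end groups 0.105 M; temperature 5 °C; the very flask that is asked about, followed so far
- Friday's: second end groups 0.052 M; temperature 0 °C; run made earlier
- flask: second end groups 0.105 M; temperature 5 °C; time 80 min

| run | time / min | links / % |
|---|---|---|
| Wednesday's | 5.00 | 25 |
| Wednesday's | 15.0 | 30 |
| Wednesday's | 30.0 | 30 |
| Wednesday's | 40.0 | 32 |
| Wednesday's | 60.0 | 29 |
| Wednesday's | 80.0 | 27 |
| Friday's | 1.33 | 7 |
| Friday's | 2.00 | 9 |
| Friday's | 3.00 | 11 |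
| Friday's | 5.00 | 13 |
| Friday's | 10.0 | 7 |
| Friday's | 15.0 | 8 |

(readings scatter by 2 percentage points)

- what is added takes up no volume worth counting
- a reading or a percentage of links counts all its forms, free or not

- oak: change nothing and wait 80 min more
- maple: at 80 min add first end groups, 50.0 % of the amount charged, then wait 80 min
- larch: at 80 min add second end groups, 50.0 % of the amount charged, then wait 80 min
- birch: at 80 min raise the temperature by 10 K, then wait 80 min

* links, in percent of the first end groups first charged, at 80 min
* the remedy with the largest gain of links, or "none" below 2 percentage points (oak / maple / larch / birch / none)
* links present, in percent of the first end groups first charged, after oak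
* links present, in percent of the first end groups first charged, after birch

Wednesday's readings from 15.0 min on averaged 29.6 % and lay flat within a scatter of 2 percentage points. I read that as the end of the charge, not a balance: first end groups, the limiting reagent, had reacted away, and some unseen route took what did not become links. Friday's flask settled near 9.33 %, so 17.9 % of its second end groups became links, less than the 28.2 % in Wednesday's flask, whose charge was twice as large.

Links are the small thing on Friday, so I reckoned only them. I assumed that the rate into links grows with [second end groups] and the other rate does not. Over a run in which [second end groups] falls to nothing, the share is then half the starting ratio. Scaled to Wednesday's charge, this gives 0.725: the link number, the starting rate into links over the starting rate into the other route.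

Followed through the run, it gives 26.0 % links, less than the readings. For the leftover the number falls to 0.0345, so maple gains 0.086 points, less than 2 points. Larch, oak and birch meet a flask I held to be without first end groups. I committed to none, with links staying near 29.6 %.

The forecast gave 29 % now, 28.5 % after oak, 22 % after birch and larch as best, holding that “links seem to depend more steeply on second end groups”. We parted on larch and birch.

The flask gave 27.2 %, 27.2 % after oak, 27.2 % after birch, and none.

    second end groups + links ⇌ idle adduct, settled at all times (K = 10.0 L mol⁻¹, ΔH = −22.0 kJ mol⁻¹)
    first end groups + second end groups → rings, rate k2*[first end groups] as long as [second end groups] is above zero (k = 0.204 min⁻¹, Ea = 77.0 kJ mol⁻¹)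
    first end groups + second end groups → links (k = 1.66 L mol⁻¹ min⁻¹, Ea = 55.0 kJ mol⁻¹)
    (constants at 5 °C)

Maple gained 0.079 points against my 0.086 points, and at 80.0 min the flask held 0 % of its first end groups and 72.8 % rings. In the neighbour flask with 0.026 M of second end groups, the link number scales to 0.179. Half of that, applied to its charge, gives 2.33 % links. That neighbour flask gave 2.39 % links and 23.6 % rings, with 0 % of its second end groups and 74.0 % of its first end groups remaining.

Readings and results stem from a simulated flask with constants of no real substance; the scatter is artificial.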